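Rings: A = the 4‑alkyl‑2‑aryloxyphenol ring, B = the meta‑phenylene, C = the catechol ring (C1 chain, C3‑OH, C4‑OH, C5‑OAr), D = the para‑phenylene.
Retrosynthesis: the ring A O–CH3 bond, the two ring D C–Cl bonds and the ring C C3–O bond (back to C3–Br) are functional‑group changes; the 19‑membered ring is then opened at the ring C C5–O bond to the ring D oxygen; next the ring A–O–ring B ether is cut; last, both ArCH2–CH2Ar bonds are cut as stilbene C=C bonds.
Forward: the D=A and B=C stilbenes are made by two Wittig reactions, joined through the A–O–B ether, reduced to the open bis(bibenzyl) chain, unmasked and dibrominated on ring C; the only ring, the macrocycle, is then closed by oxidative phenol coupling; bromine‑to‑hydroxyl exchange, dechlorination and demethylation finish.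
Structural feature used: in ring C the aryloxy carbon C5 lies ortho to the C4 hydroxyl and the other ortho carbon C3 bears oxygen. This is the imprint of a 4‑alkyl‑2,6‑dibromophenol after ipso attack of a second phenol's oxygen at one ortho carbon and hydroxylation at the other.
Stereochemistry: none has to be set; alkene isomer mixtures vanish on reduction and the sp3 carbon of the transient dienone is lost on rearomatisation.

Key step: step 10

Remark: the target SMILES holds no stereocentre or other stereo descriptor, so the compound is treated as achiral and no step has to control configuration.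

Step 1
Reactants: 1 3,5-dichloro-4-hydroxybenzaldehyde
Product: 2 3,5-dichloro-4-(methoxymethoxy)benzaldehyde
Conditions: MOMCl, i-Pr2NEt, CH2Cl2, 0 °C → rt
Reagents that add atoms: chloromethyl methyl ether, COCCl
Why: O‑alkylation of the acidic phenol with the reactive α‑chloro ether (MOM protection) masks the phenoxide, which would otherwise deactivate the aldehyde in the Wittig step.

Step 2
Reactants: 3 3-hydroxy-4-methoxybenzyl alcohol
Product: 4 (3-hydroxy-4-methoxybenzyl)triphenylphosphonium bromide
Conditions: PPh3·HBr, MeCN, reflux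
Reagents that add atoms: triphenylphosphine hydrobromide, [Br-].c1ccc(cc1)[PH+](c1ccccc1)c1ccccc1
Why: The p‑methoxy‑stabilised benzylic cation formed on protonation is captured by PPh3 (phosphonium salt formation from a benzylic alcohol), and the free phenol takes no part.

Step 3
Reactants: 4 (3-hydroxy-4-methoxybenzyl)triphenylphosphonium bromide; 2 3,5-dichloro-4-(methoxymethoxy)benzaldehyde
Product: 6 5-{2-[3,5-dichloro-4-(methoxymethoxy)phenyl]ethenyl}-2-methoxyphenol (E/Z mixture), via phenoxide ylide 5 (not isolated)
Conditions: KOt-Bu (2.2 equiv), THF, 0 °C → rt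
Reagents that add atoms: none
Why: Wittig olefination of the non‑enolisable aldehyde by the ylide formed with the second equivalent of base should give the stilbene, whose geometry is irrelevant because the alkene is reduced later.

Step 4
Reactants: 7 3-iodobenzyl bromide
Product: 8 (3-iodobenzyl)triphenylphosphonium bromide
Conditions: PPh3, toluene, reflux
Reagents that add atoms: triphenylphosphine, c1ccc(cc1)P(c1ccccc1)c1ccccc1
Why: SN2 quaternisation of triphenylphosphine by a benzylic bromide.

Step 5
Reactants: 8 (3-iodobenzyl)triphenylphosphonium bromide; 9 4-(methoxymethoxy)benzaldehyde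
Product: 11 1-iodo-3-{2-[4-(methoxymethoxy)phenyl]ethenyl}benzene (E/Z mixture), via benzylic ylide 10 (not isolated)
Conditions: KOt-Bu, THF, 0 °C → rt
Reagents that add atoms: none
Why: Wittig olefination with a semi‑stabilised ylide, generated with an alkoxide base that leaves the aryl iodide untouched.

Step 6
Reactants: 6 5-{2-[3,5-dichloro-4-(methoxymethoxy)phenyl]ethenyl}-2-methoxyphenol; 11 1-iodo-3-{2-[4-(methoxymethoxy)phenyl]ethenyl}benzene
Product: 12 1-{2-[3,5-dichloro-4-(methoxymethoxy)phenyl]ethenyl}-4-methoxy-3-(3-{2-[4-(methoxymethoxy)phenyl]ethenyl}phenoxy)benzene (alkene isomer mixture)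
Conditions: CuI (10 mol %), picolinic acid (20 mol %), K3PO4, DMSO, 85 °C
Reagents that add atoms: none
Why: Copper‑catalysed Ullmann O‑arylation of the ortho‑methoxy phenol by the aryl iodide should form the A–O–B ether, since aryl chlorides, MOM ethers and stilbenes are inert under these conditions.

Step 7
Reactants: 12 bis‑stilbene diaryl ether
Product: 13 1-{2-[3,5-dichloro-4-(methoxymethoxy)phenyl]ethyl}-4-methoxy-3-(3-{2-[4-(methoxymethoxy)phenyl]ethyl}phenoxy)benzene
Conditions: TsNHNH2, NaOAc, DME–H2O, reflux
Reagents that add atoms: none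
Why: Diimide reduction saturates both stilbene double bonds without touching the aryl chlorides, which hydrogenation over palladium would put at risk.

Step 8
Reactants: 13 bis(bibenzyl) bis‑MOM ether
Product: 14 2,6-dichloro-4-[2-(3-{3-[2-(4-hydroxyphenyl)ethyl]phenoxy}-4-methoxyphenyl)ethyl]phenol
Conditions: conc. HCl (cat.), MeOH–THF, 50 °C
Reagents that add atoms: none
Why: Acid‑catalysed acetal exchange (MOM cleavage) frees both phenols while the methyl and diaryl ethers are stable.

Step 9
Reactants: 14 2,6-dichloro-4-[2-(3-{3-[2-(4-hydroxyphenyl)ethyl]phenoxy}-4-methoxyphenyl)ethyl]phenol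
Product: 15 2,6-dibromo-4-[2-(3-{5-[2-(3,5-dichloro-4-hydroxyphenyl)ethyl]-2-methoxyphenoxy}phenyl)ethyl]phenol
Conditions: NBS (2.05 equiv), i-Pr2NH (10 mol %), CH2Cl2, 0 °C
Reagents that add atoms: N-bromosuccinimide, O=C1CCC(=O)N1Br
Why: Amine‑mediated ortho‑selective electrophilic bromination of phenols should hit only ring C, because the ring D phenol has no open ortho or para position and the aryl ether rings react far more slowly.

Step 10
Reactants: 15 2,6-dibromo-4-[2-(3-{5-[2-(3,5-dichloro-4-hydroxyphenyl)ethyl]-2-methoxyphenoxy}phenyl)ethyl]phenol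
Product: 17 19‑membered macrocyclic diaryl ether (ring C 3-bromo-4-hydroxy-5-aryloxy; ring D 2,6-dichloro-1,4-phenylene; ring A methyl ether), via macrocyclic bromodienone 16 (not isolated)
Conditions: Tl(NO3)3·3H2O (3 equiv), MeOH–THF, −20 → 0 °C, 1 mM; then Zn dust, AcOH, rt
Reagents that add atoms: none
Why: Thallium(III) should oxidise the more easily oxidised 2,6‑dibromophenol (ring C) by two electrons to a phenoxonium‑type species, the hydroxyl of the 2,6‑dichlorophenol (ring D) adds to one bromine‑bearing ortho carbon to give dienone 16, and zinc then removes the bromine from that sp3 carbon so that the ring rearomatises as the o‑aryloxyphenol. The closest known reaction type is the thallium(III) nitrate oxidative coupling of tethered o,o'‑dihalophenols to macrocyclic diaryl ethers with reductive work‑up, i.e. oxidative phenol coupling in its halogen‑controlled form. The single ring formed is the 19‑membered macrocycle, closed end‑to‑end through the C5(ring C)–O(ring D) bond under high dilution. No stereocentre remains, since the sp3 carbon of 16 arises without control and is erased by the reduction. The step needs ring selectivity and C–O over C–C selectivity: the lower oxidation potential of the dibromophenol relative to the dichlorophenol makes ring C the acceptor and ring D the oxygen donor, every ortho and para carbon of both phenols is blocked by halogen or alkyl so that only ipso attack at C–Br can end in an aromatic product, and the two ortho carbons of ring C are equivalent. Ring A is capped as its methyl ether, and para‑methoxylated dienone by‑products should be returned to phenol 15 by the zinc treatment.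

Step 11
Reactants: 17 macrocyclic bromophenol
Product: 18 macrocyclic catechol (ring C 3,4-dihydroxy-5-aryloxy; ring D 2,6-dichloro-1,4-phenylene; ring A methyl ether)
Conditions: CuI (20 mol %), 8-hydroxyquinoline (40 mol %), KOH (6 equiv), DMSO–H2O, 100 °C, Ar; then aq. HCl, Na2S2O4
Reagents that add atoms: potassium hydroxide, [K+].[OH-]
Why: Copper‑catalysed Ullmann‑type hydroxylation of an aryl bromide ortho to a phenoxide is the classical route from o‑bromophenols to catechols, and the hindered aryl chlorides should not react at this temperature.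

Step 12
Reactants: 18 macrocyclic catechol dichloride
Product: 19 macrocyclic catechol with ring A methyl ether and unsubstituted para‑phenylene ring D
Conditions: H2 (3 atm), 10% Pd/C, Et3N, MeOH–EtOAc, rt
Reagents that add atoms: none
Why: Palladium‑catalysed hydrodechlorination with an amine to take up HCl removes both blocking chlorines, while diaryl ethers and the catechol are stable to hydrogenolysis.

Step 13
Reactants: 19 macrocyclic mono‑methyl ether
Product: 20 CNP0495401.0 (target; ring A phenol, ring C catechol)
Conditions: BBr3, CH2Cl2, −78 → 0 °C; then H2O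
Reagents that add atoms: none
Why: Boron tribromide demethylation cleaves the one aryl methyl ether and leaves the two diaryl ether bonds intact.

Compound list
1 | 3,5-dichloro-4-hydroxybenzaldehyde | O=Cc1cc(Cl)c(O)c(Cl)c1 | starting material
2 | 3,5-dichloro-4-(methoxymethoxy)benzaldehyde | COCOc1c(Cl)cc(C=O)cc1Cl | intermediate
3 | 3-hydroxy-4-methoxybenzyl alcohol | COc1ccc(CO)cc1O | starting material
4 | (3-hydroxy-4-methoxybenzyl)triphenylphosphonium bromide | COc1ccc(C[P+](c2ccccc2)(c2ccccc2)c2ccccc2)cc1O.[Br-] | intermediate
5 | potassium 2-methoxy-5-[(triphenylphosphoranylidene)methyl]phenolate (phenoxide ylide) | COc1ccc(C=P(c2ccccc2)(c2ccccc2)c2ccccc2)cc1[O-].[K+] | intermediate (not isolated)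
6 | 5-{2-[3,5-dichloro-4-(methoxymethoxy)phenyl]ethenyl}-2-methoxyphenol, E/Z mixture | COCOc1c(Cl)cc(C=Cc2ccc(OC)c(O)c2)cc1Cl | intermediate
7 | 3-iodobenzyl bromide | BrCc1cccc(I)c1 | starting material
8 | (3-iodobenzyl)triphenylphosphonium bromide | Ic1cccc(C[P+](c2ccccc2)(c2ccccc2)c2ccccc2)c1.[Br-] | intermediate
9 | 4-(methoxymethoxy)benzaldehyde | COCOc1ccc(C=O)cc1 | starting material
10 | (3-iodobenzylidene)triphenylphosphorane (benzylic ylide) | Ic1cccc(C=P(c2ccccc2)(c2ccccc2)c2ccccc2)c1 | intermediate (not isolated)
11 | 1-iodo-3-{2-[4-(methoxymethoxy)phenyl]ethenyl}benzene, E/Z mixture | COCOc1ccc(C=Cc2cccc(I)c2)cc1 | intermediate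
12 | 1-{2-[3,5-dichloro-4-(methoxymethoxy)phenyl]ethenyl}-4-methoxy-3-(3-{2-[4-(methoxymethoxy)phenyl]ethenyl}phenoxy)benzene, alkene isomer mixture | COCOc1ccc(C=Cc2cccc(Oc3cc(C=Cc4cc(Cl)c(OCOC)c(Cl)c4)ccc3OC)c2)cc1 | intermediate
13 | 1-{2-[3,5-dichloro-4-(methoxymethoxy)phenyl]ethyl}-4-methoxy-3-(3-{2-[4-(methoxymethoxy)phenyl]ethyl}phenoxy)benzene | COCOc1ccc(CCc2cccc(Oc3cc(CCc4cc(Cl)c(OCOC)c(Cl)c4)ccc3OC)c2)cc1 | intermediate
14 | 2,6-dichloro-4-[2-(3-{3-[2-(4-hydroxyphenyl)ethyl]phenoxy}-4-methoxyphenyl)ethyl]phenol | Oc1ccc(CCc2cccc(Oc3cc(CCc4cc(Cl)c(O)c(Cl)c4)ccc3OC)c2)cc1 | intermediate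
15 | 2,6-dibromo-4-[2-(3-{5-[2-(3,5-dichloro-4-hydroxyphenyl)ethyl]-2-methoxyphenoxy}phenyl)ethyl]phenol | Oc1c(Br)cc(CCc2cccc(Oc3cc(CCc4cc(Cl)c(O)c(Cl)c4)ccc3OC)c2)cc1Br | intermediate (precursor of the key step)
16 | macrocyclic 2,6-dibromo-6-aryloxycyclohexa-2,4-dienone (ring C dearomatised, ring D oxygen on the sp3 carbon, racemic) | COc1ccc2cc1Oc1cccc(c1)CCC1=CC(Br)(Oc3c(Cl)cc(cc3Cl)CC2)C(=O)C(Br)=C1 | intermediate (not isolated)
17 | 19‑membered macrocycle, ring C 3-bromo-4-hydroxy-5-aryloxy, ring D 2,6-dichloro-1,4-phenylene, ring A methyl ether | COc1ccc2cc1Oc1cccc(c1)CCc1cc(Br)c(O)c(c1)Oc1c(Cl)cc(cc1Cl)CC2 | intermediate (product of the key step)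
18 | 19‑membered macrocycle, ring C 3,4-dihydroxy-5-aryloxy, ring D 2,6-dichloro-1,4-phenylene, ring A methyl ether | COc1ccc2cc1Oc1cccc(c1)CCc1cc(O)c(O)c(c1)Oc1c(Cl)cc(cc1Cl)CC2 | intermediate
19 | 19‑membered macrocycle, ring C catechol, ring D 1,4-phenylene, ring A methyl ether | COc1ccc2cc1Oc1cccc(c1)CCc1cc(O)c(O)c(c1)Oc1ccc(cc1)CC2 | intermediate
20 | CNP0495401.0 | Oc1ccc2cc1Oc1cccc(c1)CCc1cc(O)c(O)c(c1)Oc1ccc(cc1)CC2 | target

Total step count: 13. Longest linear sequence: 10 steps (steps 1, 3, 6, 7, 8, 9, 10, 11, 12, 13).

Steps most likely to fail, riskiest first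

Step 10. The chain may couple between molecules and give dimers and oligomers instead of the macrocycle. Oxidation may also start on the dichlorophenol ring, which would place the ether oxygen on the wrong ring, or methanol may capture the oxidised ring at its alkyl‑bearing para carbon faster than the second phenol reaches an ortho carbon. The fallback closes the same C5–O bond by copper‑mediated aryl ether formation and takes ring C from commercial 3-bromo-4,5-dimethoxybenzaldehyde, so that both catechol oxygens are present from the start. It sets out from 8, 4 and 9 and returns at 20. Wittig reaction of 8 with that aldehyde should give 1-bromo-5-[2-(3-iodophenyl)ethenyl]-2,3-dimethoxybenzene F1, and Wittig reaction of 4 with 9 should give 2-methoxy-5-{2-[4-(methoxymethoxy)phenyl]ethenyl}phenol F2. Ullmann coupling of F2 at the iodide of F1 under the conditions of step 6 should give the bis‑stilbene diaryl ether F3, diimide reduction the bis(bibenzyl) F4, and HCl in methanol the open‑chain bromo phenol F5. Intramolecular Ullmann coupling of the ring D phenol with the ring C bromide (CuI, N,N-dimethylglycine, Cs2CO3, dioxane, 110 °C, high dilution) should give the macrocyclic trimethyl ether F6, which BBr3 converts into 20.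

Step 11. Bromine may be lost by reduction instead of substitution, turnover at the doubly ortho‑substituted carbon may be slow, and the catecholate may be oxidised to a quinone under the hot alkaline copper conditions. The fallback replaces the copper substitution by metalation, borylation and oxidation; it sets out from 17 and returns at 18. Protection of the phenol (MOMCl, i-Pr2NEt) should give the macrocyclic MOM ether F7. Bromine–lithium exchange (n-BuLi, THF, −78 °C), trapping with B(OMe)3 and oxidation of the borate (H2O2, NaOH) should give the MOM‑protected hydroxy macrocycle F8, and HCl in methanol then gives 18.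

Step 6. O‑Arylation of the ortho‑substituted phenol may be slow, and reductive loss of iodine from 11 may then take over. The fallback reverses the coupling polarity to a room‑temperature oxidative copper coupling; it sets out from 11 and returns at 12. Iodine–magnesium exchange (i-PrMgCl·LiCl, THF, −20 °C), B(OMe)3 and aqueous work‑up should give {3-[2-(4-(methoxymethoxy)phenyl)ethenyl]phenyl}boronic acid F9, and Chan–Lam coupling with phenol 6 (Cu(OAc)2, pyridine, 4 Å MS, CH2Cl2, air, rt) forms the same ether and gives 12.

Further compounds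
F1 | step 10 | 1-bromo-5-[2-(3-iodophenyl)ethenyl]-2,3-dimethoxybenzene | COc1cc(C=Cc2cccc(I)c2)cc(Br)c1OC
F2 | step 10 | 2-methoxy-5-{2-[4-(methoxymethoxy)phenyl]ethenyl}phenol | COCOc1ccc(C=Cc2ccc(OC)c(O)c2)cc1
F3 | step 10 | bis‑stilbene diaryl ether with ring C 3-bromo-4,5-dimethoxy and ring D MOM ether | COCOc1ccc(C=Cc2ccc(OC)c(Oc3cccc(C=Cc4cc(OC)c(OC)c(Br)c4)c3)c2)cc1
F4 | step 10 | bis(bibenzyl) diaryl ether with ring C 3-bromo-4,5-dimethoxy and ring D MOM ether | COCOc1ccc(CCc2ccc(OC)c(Oc3cccc(CCc4cc(OC)c(OC)c(Br)c4)c3)c2)cc1
F5 | step 10 | 4-[2-(3-{3-[2-(3-bromo-4,5-dimethoxyphenyl)ethyl]phenoxy}-4-methoxyphenyl)ethyl]phenol | Oc1ccc(CCc2ccc(OC)c(Oc3cccc(CCc4cc(OC)c(OC)c(Br)c4)c3)c2)cc1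
F6 | step 10 | macrocyclic trimethyl ether of the target (ring A OMe, ring C 3,4-di-OMe) | COc1ccc2cc1Oc1cccc(c1)CCc1cc(OC)c(OC)c(c1)Oc1ccc(cc1)CC2
F7 | step 11 | MOM ether of macrocycle 17 (ring C 3-bromo-4-methoxymethoxy-5-aryloxy) | COc1ccc2cc1Oc1cccc(c1)CCc1cc(Br)c(OCOC)c(c1)Oc1c(Cl)cc(cc1Cl)CC2
F8 | step 11 | macrocycle with ring C 3-hydroxy-4-methoxymethoxy-5-aryloxy | COc1ccc2cc1Oc1cccc(c1)CCc1cc(O)c(OCOC)c(c1)Oc1c(Cl)cc(cc1Cl)CC2
F9 | step 6 | {3-[2-(4-(methoxymethoxy)phenyl)ethenyl]phenyl}boronic acid | COCOc1ccc(C=Cc2cccc(B(O)O)c2)cc1
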